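My unit was the charge of substrate: product amounts below are fractions of it, and the coupling partner's remainder is told of its own charge.

- north: substrate 0.30 M; coupling partner 3.00 equiv; time 3.0 min
- south: substrate 0.30 M; coupling partner 1.50 equiv; time 3.0 min

    substrate + coupling partner → single product (k1 = 0.295 M⁻¹ s⁻¹)
    coupling partner + single product → double product (k2 = 0.356 M⁻¹ s⁻¹)
    coupling partner + double product → triple product (k3 = 0.00497 M⁻¹ s⁻¹)
    substrate + double product → side product (k4 = 0.0370 M⁻¹ s⁻¹)

- which of the two there is more of at the end, counted by the substrate in each, north (triple product / side product)
- which of the two there is more of at the end, counted by the substrate in each, south (triple product / side product)
- final triple product, as a percentage of the substrate charged, in north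
- final triple product, as a percentage of the substrate charged, in south

I turned two settings by hand, first the coupling partner, then the time.

The second coupling has a far larger constant than the third, and in south the half-life of single product by its step, 0.072 min, is far shorter than that of double product by the third coupling, 5.2 min. So I let each substrate take two partners first and reckoned the third coupling on the remainder.

North then had a surplus of 1.00, equal to its double product, so the rate went as the square of what was unreacted. The third constant times substrate concentration times time is 0.268, the third-step clock. Integrating gives the clock over one plus the clock, so triple product in north is 21.2%. Step 4 held against step 1, in substrate units, allowed 8.36% side product, so north favoured triple product.

South was short by 0.500. I gave the third coupling a share of the partner charge by the ratio of third to second constant, 2.09%. The substrate beyond the partner's reach allowed 50.0% side product in substrate units, so south favoured side product.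

With ten times the time, the clock gave north 72.9%. South had no surplus for the clock to act on, so I expected no gain there.

The forecast said triple product in north, at 21% (17% to 25%), and side product in south, with triple product at 1% (0.6% to 1.6%), since “the partner runs out during the fast first two steps”.

The simulation gave north 20.7% triple product against 3.92% side product. South gave 0.980% against 21.5%, with its limiting reagent, the coupling partner, at 0.122% of its own charge. Left ten times as long, north reached 72.6% and south 0.985%; in south the later reading made no difference.

North charged like south held 0.980% triple product instead of 20.7%, so the difference in equivalents of coupling partner is the main reason for the gap.

The neighbour with 3.80 equiv of partner, otherwise like south, has a surplus of 1.80. Unequal amounts turn the integral exponential: with E the exponential of the clock times the surplus's excess over double product, 1.24, the numerator is the surplus times the excess of E over one, the denominator is the product of surplus and E, minus one, and their ratio gives triple product as 35.1%. That flask held 33.9%.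

Its constants were set for the occasion; no experiment stands behind them.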